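The constants used here are assumed; the flask was simulated.

The constants come first, since they answer your quick question, and they go against your hunch that the coldest flask gives the cleanest target.

common to all: substrate 10 mM; partner 11.0 mM; time 30 s
- Tuesday's: temperature 30 °C
- Friday's: temperature 15 °C
- Saturday's: temperature 0 °C
- Monday's: at 0 °C until 10 s, from then on at 30 °C

    substrate + partner → target (k1 = 2.0 L mol⁻¹ s⁻¹, Ea1 = 52.0 kJ mol⁻¹)
    substrate + partner → isomer of the product (k2 = 0.14 L mol⁻¹ s⁻¹, Ea2 = 45.0 kJ mol⁻¹)
    substrate + partner → second isomer (k3 = 0.039 L mol⁻¹ s⁻¹, Ea3 = 63.0 kJ mol⁻¹)
    partner → decomposed reagent (k4 = 0.0012 s⁻¹, Ea4 = 75.0 kJ mol⁻¹)
    (constants at 0 °C)

1. the best flask by share of target in all that became target or isomer of the product or second isomer; "all alike" if 1.5 percentage points covers them all (Tuesday's / Friday's / Saturday's / Monday's / all alike)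
2. share of target in all that became target or isomer of the product or second isomer, Tuesday's
3. share of target in all that became target or isomer of the product or second isomer, Friday's
4. share of target in all that became target or isomer of the product or second isomer, Saturday's
5. share of target in all that became target or isomer of the product or second isomer, Monday's

Here is the reckoning I would commit to. Target, isomer of the product and second isomer each form from one substrate meeting one partner, so at one temperature their rates stand in the ratio of their constants, and at that temperature the ratio stays put as the two concentrations fall. Freeze it and call it the split: the constant of the step to target over the sum of the three product constants, which is the selectivity of the flask at one temperature. At 0 °C the split is 91.8%.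

Going to 30 °C speeds the step to second isomer by 16, and each other step gains that factor raised to its activation energy over that step's. So the step to target gains 9.64, more than the 7.11 of the step to isomer of the product and less than the second isomer's. The hot split comes to 92.3%, higher than the cold one, which is where I part from your hunch. The gap is 0.50 percentage points, smaller than the margin of 1.5 points. The loss of partner to decomposed reagent makes none of the three products, so it stays outside the split. I expect Tuesday's at the hot split, Saturday's at the cold one, and Friday's and Monday's between them, so the flasks count as alike.

The forecast gives 92.3% for Tuesday's, 92.2% for Friday's, 91.8% for Saturday's and 92.2% for Monday's, and its verdict is all alike. Its ground is that, of the two isomers, “their temperature shifts nearly cancel”.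

The simulation gives 92.3% for Tuesday's, 92.2% for Friday's, 91.8% for Saturday's and 92.2% for Monday's, so the verdict is all alike.

In Monday's flask, the three products at 10 s amount to 19.4% of the substrate charged, made at the cold split, and what forms later comes at the hot split. Weighting the two splits by those amounts gives 92.2% for Monday's at its end. The neighbouring flask is Monday's read at 12 s, where the products stand at 41.0%, so about half of them are cold-made. The same weighting gives 92.1%, and that flask reads 92.1%, with target at 37.8% and substrate at 59.0%.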